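**Retrosynthetic overview**
- Feature addressed: the target is acyclic, and its stereochemical problem is the pseudo-meso syn-1,3-diol C3(R)/C5(S) around the C4 methylene. The two carbinol carbons differ only through the remote rings A (3,4-dihydroxy-5-methoxyphenyl on C1) and B (4-hydroxyphenyl on C7), so each centre needs its own reagent control, of opposite local sense.
- Key disconnection C4–C5: union of two nucleophilic carbons, the primary C4–B carbon of an enantioenriched 1,2-bis(boronic ester) (ring A half, C1–C4) and a sparteine-configured α-oxy carbanion at C5 (ring B half, C5–C7), by a boronate 1,2-metallate shift; both C–B bonds are then oxidised to the diol.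
- C3 is set one step earlier by Pt-catalysed enantioselective diboration of the ring A 4-aryl-but-1-ene; C5 is set in the key step by (+)-sparteine. No ring is formed at any stage.
- Halves: the ring A butene comes from 5-hydroxyvanillin (benzylation, reduction, chlorination, allyl Grignard coupling); the ring B benzoate comes from 3-[4-(benzyloxy)phenyl]propan-1-ol. The end game is hydrogenolysis of three benzyl ethers, which leaves the ring A methyl ether untouched.

Key step: step 7

Assumption: the (S,S)-antipode of the TADDOL-derived phosphonite is taken to deliver the (S)-1,2-bis(boronic ester) 6 (the sense that gives (R)-1,2-diols from 1-alkenes on oxidation); if the catalyst's sense is the reverse, its (R,R)-antipode is used and nothing else changes.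

**Step 1**
Reactants: 1 3,4-dihydroxy-5-methoxybenzaldehyde (5-hydroxyvanillin)
Product: 2 3,4-bis(benzyloxy)-5-methoxybenzaldehyde
Conditions: BnBr, K2CO3, DMF, 60 °C, N2
Reagents that add atoms: benzyl bromide, BrCc1ccccc1
Why: Williamson etherification of both phenoxides; benzyl is chosen because it survives organometallics and alkaline peroxide and is removed at the end without touching the methyl ether.

**Step 2**
Reactants: 2 3,4-bis(benzyloxy)-5-methoxybenzaldehyde
Product: 3 [3,4-bis(benzyloxy)-5-methoxyphenyl]methanol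
Conditions: NaBH4, MeOH/THF, 0 °C
Reagents that add atoms: none
Why: Chemoselective borohydride reduction of the aryl aldehyde to the benzylic alcohol.

**Step 3**
Reactants: 3 [3,4-bis(benzyloxy)-5-methoxyphenyl]methanol
Product: 4 1,2-bis(benzyloxy)-5-(chloromethyl)-3-methoxybenzene
Conditions: SOCl2, cat. DMF, CH2Cl2, 0 °C to rt; used crude
Reagents that add atoms: thionyl chloride, ClS(Cl)=O
Why: Deoxychlorination of an electron-rich benzylic alcohol through its chlorosulfite, a standard route to alkoxy-substituted benzyl chlorides.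

**Step 4**
Reactants: 4 1,2-bis(benzyloxy)-5-(chloromethyl)-3-methoxybenzene
Product: 5 1,2-bis(benzyloxy)-5-(but-3-en-1-yl)-3-methoxybenzene
Conditions: allylMgBr, THF, 0 °C to rt
Reagents that add atoms: allylmagnesium bromide, C=CC[Mg]Br
Why: Uncatalysed substitution of a benzylic chloride by an allyl Grignard reagent gives the 4-aryl-but-1-ene (C1–C4 of the chain) directly.

**Step 5**
Reactants: 5 1,2-bis(benzyloxy)-5-(but-3-en-1-yl)-3-methoxybenzene
Product: 6 (S)-2,2'-[4-(3,4-bis(benzyloxy)-5-methoxyphenyl)butane-1,2-diyl]bis(4,4,5,5-tetramethyl-1,3,2-dioxaborolane)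
Conditions: B2pin2, cat. Pt(dba)3, cat. (S,S)-3,5-diisopropylphenyl-TADDOL phenylphosphonite, THF, 60 °C
Reagents that add atoms: bis(pinacolato)diboron, CC1(C)OB(OC1(C)C)B1OC(C)(C)C(C)(C)O1
Why: Pt(0)-catalysed enantioselective syn-1,2-diboration of a monosubstituted alkene; insertion of the alkene into Pt–B inside the chiral phosphonite pocket sets C3, and the aryl ethers are inert.

**Step 6**
Reactants: 7 3-[4-(benzyloxy)phenyl]propan-1-ol
Product: 8 3-[4-(benzyloxy)phenyl]propyl 2,4,6-triisopropylbenzoate
Conditions: 2,4,6-triisopropylbenzoic acid, PPh3, DIAD, THF, 0 °C to rt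
Reagents that add atoms: 2,4,6-triisopropylbenzoic acid, CC(C)c1cc(C(C)C)c(C(=O)O)c(C(C)C)c1
Why: Mitsunobu esterification of a primary alcohol installs the hindered benzoate that later directs α-lithiation and serves as the leaving group in the 1,2-shift.

**Step 7**
Reactants: 6 (S)-2,2'-[4-(3,4-bis(benzyloxy)-5-methoxyphenyl)butane-1,2-diyl]bis(4,4,5,5-tetramethyl-1,3,2-dioxaborolane); 8 3-[4-(benzyloxy)phenyl]propyl 2,4,6-triisopropylbenzoate
Product: 12 (3R,5S)-1-[3,4-bis(benzyloxy)-5-methoxyphenyl]-7-[4-(benzyloxy)phenyl]heptane-3,5-diol, via lithiated benzoate 9 (not isolated), via boronate complex 10 (not isolated), via 1,3-bis(boronic ester) 11 (not isolated)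
Conditions: 8, (+)-sparteine, s-BuLi, Et2O, −78 °C; then 6, −78 °C to reflux; then THF, aq. NaOH, H2O2, 0 °C to rt
Reagents that add atoms: hydrogen peroxide, OO
Why: s-BuLi/(+)-sparteine removes the pro-R α-hydrogen of 8 under direction by the benzoate carbonyl and gives the configurationally stable (R)-lithio benzoate 9 at −78 °C, which adds with retention to the less hindered primary boron of 6 to form boronate complex 10. On warming, the C4 methylene migrates from boron to C5 anti-periplanar to the departing benzoate (1,2-metallate shift with inversion at C5), so the C4–C5 bond joins two carbons that are both nucleophilic (a C–B carbon and an α-oxy carbanion), and alkaline peroxide then converts both C–B bonds of 11 into C–O bonds with retention. The closest known reaction type is the lithiation–borylation homologation of enantioenriched 1,2-bis(boronic esters) with sparteine-ligated lithiated benzoates or carbamates to give 1,3-bis(boronic esters) and, after oxidation, 1,3-diols. No ring is closed. C5 (S) is controlled by the sparteine antipode alone and C3 (R) is carried from 6, so the pseudo-meso syn pattern, which no single reagent could impose on two near-identical carbinol sites, arises from two independent reagent-controlled events. The step needs primary-over-secondary boron selectivity, secured by the steric difference between the CH2–B and CH–B sites of 6, and α-lithiation of 8 in preference to benzylic or ortho lithiation of its aryl benzyl ether, secured by the complex-induced proximity effect of the benzoate in Et2O at −78 °C.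

**Step 8**
Reactants: 12 (3R,5S)-1-[3,4-bis(benzyloxy)-5-methoxyphenyl]-7-[4-(benzyloxy)phenyl]heptane-3,5-diol
Product: 13 (3R,5S)-1-(3,4-dihydroxy-5-methoxyphenyl)-7-(4-hydroxyphenyl)heptane-3,5-diol
Conditions: H2 (1 atm), Pd/C, EtOAc/MeOH, rt; filtration and concentration under argon
Reagents that add atoms: none
Why: Hydrogenolysis of the three aryl benzyl ethers under neutral conditions; the non-benzylic secondary alcohols, the methyl ether and both stereocentres are unaffected.

**Compound list**
1 | 3,4-dihydroxy-5-methoxybenzaldehyde (5-hydroxyvanillin) | COc1cc(C=O)cc(O)c1O | starting material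
2 | 3,4-bis(benzyloxy)-5-methoxybenzaldehyde | COc1cc(C=O)cc(OCc2ccccc2)c1OCc1ccccc1 | intermediate
3 | [3,4-bis(benzyloxy)-5-methoxyphenyl]methanol | COc1cc(CO)cc(OCc2ccccc2)c1OCc1ccccc1 | intermediate
4 | 1,2-bis(benzyloxy)-5-(chloromethyl)-3-methoxybenzene | COc1cc(CCl)cc(OCc2ccccc2)c1OCc1ccccc1 | intermediate
5 | 1,2-bis(benzyloxy)-5-(but-3-en-1-yl)-3-methoxybenzene | COc1cc(CCC=C)cc(OCc2ccccc2)c1OCc1ccccc1 | intermediate
6 | (S)-2,2'-[4-(3,4-bis(benzyloxy)-5-methoxyphenyl)butane-1,2-diyl]bis(4,4,5,5-tetramethyl-1,3,2-dioxaborolane) | COc1cc(CC[C@@H](B2OC(C)(C)C(C)(C)O2)CB2OC(C)(C)C(C)(C)O2)cc(OCc2ccccc2)c1OCc1ccccc1 | intermediate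
7 | 3-[4-(benzyloxy)phenyl]propan-1-ol | OCCCc1ccc(OCc2ccccc2)cc1 | starting material
8 | 3-[4-(benzyloxy)phenyl]propyl 2,4,6-triisopropylbenzoate | CC(C)c1cc(C(C)C)c(C(=O)OCCCc2ccc(OCc3ccccc3)cc2)c(C(C)C)c1 | intermediate
9 | (R)-1-lithio-3-[4-(benzyloxy)phenyl]propyl 2,4,6-triisopropylbenzoate, (+)-sparteine complex (drawn without the diamine) | [Li][C@@H](OC(=O)c1c(C(C)C)cc(C(C)C)cc1C(C)C)CCc1ccc(OCc2ccccc2)cc1 | intermediate (not isolated)
10 | lithium boronate complex formed from 9 at the primary boron of 6 | COc1cc(CC[C@@H](B2OC(C)(C)C(C)(C)O2)C[B-]2(OC(C)(C)C(C)(C)O2)[C@@H](OC(=O)c2c(C(C)C)cc(C(C)C)cc2C(C)C)CCc2ccc(OCc3ccccc3)cc2)cc(OCc2ccccc2)c1OCc1ccccc1.[Li+] | intermediate (not isolated)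
11 | 2,2'-[(3R,5S)-1-(3,4-bis(benzyloxy)-5-methoxyphenyl)-7-(4-(benzyloxy)phenyl)heptane-3,5-diyl]bis(4,4,5,5-tetramethyl-1,3,2-dioxaborolane) | COc1cc(CC[C@@H](B2OC(C)(C)C(C)(C)O2)C[C@@H](B2OC(C)(C)C(C)(C)O2)CCc2ccc(OCc3ccccc3)cc2)cc(OCc2ccccc2)c1OCc1ccccc1 | intermediate (not isolated)
12 | (3R,5S)-1-[3,4-bis(benzyloxy)-5-methoxyphenyl]-7-[4-(benzyloxy)phenyl]heptane-3,5-diol | COc1cc(CC[C@@H](O)C[C@@H](O)CCc2ccc(OCc3ccccc3)cc2)cc(OCc2ccccc2)c1OCc1ccccc1 | intermediate
13 | (3R,5S)-1-(3,4-dihydroxy-5-methoxyphenyl)-7-(4-hydroxyphenyl)heptane-3,5-diol | COc1cc(CC[C@@H](O)C[C@@H](O)CCc2ccc(O)cc2)cc(O)c1O | target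

**Step count and risks**
Total steps: 8. Longest linear sequence: 7 (steps 1–5, 7, 8).

Steps most likely to fail:

1. Step 7. The base may deprotonate the ArO–CH2Ph position of 8 in competition with the benzoate-directed α-lithiation, the lithiated benzoate may also add to the secondary boron of 6, or the 1,2-shift may stall; each lowers the yield or the diastereomeric purity of 12. The fallback sets out from 5 and 7 and returns at 12. Tsuji–Wacker oxidation of 5 (PdCl2, CuCl, O2, DMF/H2O) should give the methyl ketone 4-[3,4-bis(benzyloxy)-5-methoxyphenyl]butan-2-one F1, and Dess–Martin oxidation of 7 should give 3-[4-(benzyloxy)phenyl]propanal F2. Enolisation of F1 on the methyl side with Ipc2BCl/Et3N (borane antipode chosen for the 5S carbinol) and aldol addition to F2 should give (S)-1-[3,4-bis(benzyloxy)-5-methoxyphenyl]-7-[4-(benzyloxy)phenyl]-5-hydroxyheptan-3-one F3. Narasaka–Prasad reduction of F3 (Et2BOMe, NaBH4, THF/MeOH, −78 °C) sets C3 syn to C5 by chelate control and delivers 12.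

2. Step 5. Facial discrimination of the unbiased terminal alkene may be insufficient, or turnover may be slow; the first would erode the configurational purity at C3 that step 7 relies on. The fallback sets out from 5 and returns at 6. Cross-metathesis of 5 with vinylboronic acid pinacol ester (second-generation Ru benzylidene catalyst, CH2Cl2, 40 °C) should give 2-[(E)-4-(3,4-bis(benzyloxy)-5-methoxyphenyl)but-1-en-1-yl]-4,4,5,5-tetramethyl-1,3,2-dioxaborolane F4. Enantioselective Cu-catalysed protoboration of F4 (B2pin2, CuCl, chiral N-heterocyclic carbene ligand of the appropriate antipode, NaOt-Bu, MeOH, THF) places the second boron on C3 and gives 6.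

3. Step 4. The electron-rich benzylic chloride 4 may ionise and self-alkylate or undergo Wurtz-type homocoupling before the Grignard reagent captures it. The fallback sets out from 2 and returns at 5, bypassing 3 and 4. Addition of allylmagnesium bromide to 2 (THF, 0 °C) should give racemic 1-[3,4-bis(benzyloxy)-5-methoxyphenyl]but-3-en-1-ol F5. Ionic deoxygenation of F5 with Et3SiH/BF3·OEt2 (CH2Cl2, −78 to 0 °C), through the benzylic cation stabilised by the para-benzyloxy group, gives 5.

**Further compounds**
F1 | step 7 | 4-[3,4-bis(benzyloxy)-5-methoxyphenyl]butan-2-one | COc1cc(CCC(C)=O)cc(OCc2ccccc2)c1OCc1ccccc1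
F2 | step 7 | 3-[4-(benzyloxy)phenyl]propanal | O=CCCc1ccc(OCc2ccccc2)cc1
F3 | step 7 | (S)-1-[3,4-bis(benzyloxy)-5-methoxyphenyl]-7-[4-(benzyloxy)phenyl]-5-hydroxyheptan-3-one | COc1cc(CCC(=O)C[C@@H](O)CCc2ccc(OCc3ccccc3)cc2)cc(OCc2ccccc2)c1OCc1ccccc1
F4 | step 5 | 2-[(E)-4-(3,4-bis(benzyloxy)-5-methoxyphenyl)but-1-en-1-yl]-4,4,5,5-tetramethyl-1,3,2-dioxaborolane | COc1cc(CC/C=C/B2OC(C)(C)C(C)(C)O2)cc(OCc2ccccc2)c1OCc1ccccc1
F5 | step 4 | 1-[3,4-bis(benzyloxy)-5-methoxyphenyl]but-3-en-1-ol (racemic) | COc1cc(C(O)CC=C)cc(OCc2ccccc2)c1OCc1ccccc1
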